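(All runs were computed with made-up constants.)

We decide to reckon in concentrations of J used rather than in percent of the charge, and to follow one molecule through its forks. Gas E dissolves as L, L and J meet on catalyst D to give Z, and Z on D may go on to G.

| flask | J | E | D | remark | time |
|---|---|---|---|---|---|
| amber | 0.047 M | 16 mM (held) | 10 mM | run made earlier |  |
| red | 0.097 M | 16 mM (held) | 10 mM | run made earlier |  |
| ochre | 0.17 M | 16 mM (held) | 10 mM | run made earlier |  |
| alpha | 0.050 M | 16 mM (held) | 10 mM |  | 4.0 min |
| epsilon | 0.10 M | 16 mM (held) | 10 mM |  | 4.0 min |
| theta | 0.20 M | 16 mM (held) | 10 mM |  | 4.0 min |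

- amber (time / min: Z / %, J / %): 0.250: 2.2, 100.4; 0.667: 3.1, 96.5; 1.33: 7.1, 91.2; 2.00: 12.4, 87.6; 3.00: 21.3, 74.2
- red (time / min: Z / %, J / %): 0.250: 2.0, 98.8; 0.417: 1.6, 98.1; 0.833: 2.7, 96.1; 1.33: 4.1, 94.9; 3.00: 13.1, 85.1
- ochre (time / min: Z / %, J / %): 0.250: 0, 101.0; 0.417: 1.9, 97.8; 0.833: 0.8, 97.5; 1.33: 4.0, 94.6; 3.00: 8.8, 91.0

(readings scatter by 1 percentage point)

- at the start none of L is dissolved
- steps under discussion: E <-> L; J + L + D -> D + Z; D + Z -> D + G
- "hardly changes" means that all values lie within two and a half points (for a concentration: within two and a half percent of the largest)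

1. amount of Z at the end, in percent of the J charged for alpha, epsilon, theta, in this order
2. how the row runs (rises all the way / hardly changes / falls, then rises / rises, then falls / falls all the way)

By 3.00 min amber, red and ochre have used 12.1 mM, 14.5 mM and 15.3 mM of J. The charge rises 3.62-fold across these runs, but the amount used rises 1.26-fold, so we treat the amount used as weakly tied to the charge. From 1.33 min onward the three runs use on average 4.71 mM min⁻¹. We extend each run to 4.0 min at that pace and divide by the charge of its new neighbour, so alpha, epsilon and theta should have used 33.7%, 19.2% and 10.0% of their J.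

The fork we follow is whether a Z stays Z or goes on to G. If Z is made steadily and each Z has the same small chance per minute of going on, its mean age is half the elapsed time, and the share lost to G grows in proportion to time. At 3.00 min amber's gap between J used and Z found reads 4.5 percentage points, a reading of 17.4% of its used J lost, which would leave 76.8% kept at 4.0 min.

That is the weak link, since one gap carries the scatter of two readings, each 1 point. At the same time ochre's gap reads 0.2 points and red's 1.8 points. Every percent reading has the same scatter, so we add the gaps and the percentages used over the three runs. This gives a lost share of 13.1%, hence a wear, the chance per minute that a Z goes to G, of 0.0872 min⁻¹. The keep, the share of used J still standing as Z at 4.0 min (the selectivity for Z), is then 82.6%. Our row is 27.8%, 15.8% and 8.26%, falling all the way.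

The forecast gave 29%, 17.5% and 10.5%, falls all the way: “Percent Z therefore falls as J rises.” The flask gives 25.3%, 15.8% and 8.79%, falls all the way.

    E ⇌ L, rate k1*(csat - [L]) (kL = 0.00637 s⁻¹)
    J + L + D → D + Z (k = 49.9 M⁻² s⁻¹)
    D + Z → D + G (k = 0.198 M⁻¹ s⁻¹)

In alpha, Z is made 6.30 times faster than it is used up at 1.90 min, and 2.80 times faster at 4.00 min, so Z is still gaining by a narrower margin. Our keep on the 31.2% alpha has used gives 25.8%, and alpha holds 25.3% of Z. On the 11.0% theta has used it gives 9.05%, and theta holds 8.79% of Z.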